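The plan rests on cutting ring C at C2–C3 and O1–C2. Because C2 carries ring B and C3 carries the oxepine methylene C9, the C2=C3 bond is the enone of a cyclic chalcone: ring-A ketone carbon C4 with its α-carbon C3, and ring-B formyl carbon C2. One amine-mediated operation therefore closes the oxepine (aldol condensation) and the pyranone (phenol conjugate addition) to a flavanone, which is dehydrogenated afterwards. The precursor is a 2,6-dihydroxy-4-methoxyphenyl ketone whose chain (C3–C9–C10) ends in an aryl ether to a 4-silyloxysalicylaldehyde; C10 (R) comes from an S epoxide opened with inversion. The C6 alkenyl group is added last by iodination and Suzuki coupling.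

Key step: step 10

Remark: atoms are named with flavone numbering (ring C: O1, C2, C3, C4; ring A: C4a–C8a; ring B: C1'–C6'), the oxepine methylene on C3 is C9 and the carbinol-bearing stereocentre is C10 (R in the target); the L-fructose-derived Shi ketone is assumed to be purchasable (it is also made from L-sorbose).

Step 1
Reactants: 1 2-methylbut-3-en-2-ol
Product: 2 ethyl 5-methylhex-4-enoate
Conditions: MeC(OEt)3 (5 equiv), EtCO2H (cat.), 140 °C, EtOH distilled off
Reagents that add atoms: triethyl orthoacetate, CCOC(C)(OCC)OCC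
Why: The Johnson–Claisen rearrangement of the tertiary allylic alcohol passes through its ketene acetal and a chair [3,3] shift, which attaches the two-carbon ester unit to the terminal alkene carbon and leaves the isopropylidene alkene needed for epoxidation.

Step 2
Reactants: 2 ethyl 5-methylhex-4-enoate
Product: 3 N-methoxy-N,5-dimethylhex-4-enamide
Conditions: MeNHOMe·HCl (1.5 equiv), iPrMgCl (3 equiv), THF, −20 °C
Reagents that add atoms: N,O-dimethylhydroxylamine hydrochloride, CNOC.Cl
Why: Aminolysis of an unhindered ethyl ester by the chloromagnesium amide of N,O-dimethylhydroxylamine is the standard Weinreb amide synthesis, and the isolated alkene is inert to it.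

Step 3
Reactants: 3 N-methoxy-N,5-dimethylhex-4-enamide
Product: 4 3-[(2S)-3,3-dimethyloxiran-2-yl]-N-methoxy-N-methylpropanamide
Conditions: L-fructose-derived Shi ketone (enantiomer of the usual D-fructose-derived ketone, 0.3 equiv), KHSO5 (as 2KHSO5·KHSO4·K2SO4), K2CO3, Bu4NHSO4, Na2B4O7 buffer (pH 10.5), MeCN–CH2(OMe)2–H2O, 0 °C
Reagents that add atoms: potassium peroxymonosulfate, [K+].[O-]S(=O)(=O)OO
Why: Shi asymmetric epoxidation is at its best with trisubstituted alkenes, and since the D-fructose-derived dioxirane gives the R configuration at the CH carbon of RCH2–CH=CMe2 alkenes through the spiro transition state, the L-fructose-derived catalyst should give the S epoxide that step 6 inverts to 10R.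

Step 4
Reactants: 5 2,4-dihydroxybenzaldehyde
Product: 6 2-hydroxy-4-[(triisopropylsilyl)oxy]benzaldehyde
Conditions: TIPSCl (1.05 equiv), imidazole, CH2Cl2, 0 °C
Reagents that add atoms: triisopropylsilyl chloride, CC(C)[Si](Cl)(C(C)C)C(C)C
Why: This O-silylation should be regioselective because the 4-hydroxyl is the more acidic and unhindered phenol, whereas the 2-hydroxyl is held in a hydrogen bond to the formyl oxygen.

Step 5
Reactants: 6 2-hydroxy-4-[(triisopropylsilyl)oxy]benzaldehyde
Product: 7 2-(5,5-dimethyl-1,3-dioxan-2-yl)-5-[(triisopropylsilyl)oxy]phenol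
Conditions: HOCH2C(CH3)2CH2OH (3 equiv), PPTS (cat.), toluene, reflux, Dean–Stark
Reagents that add atoms: 2,2-dimethylpropane-1,3-diol, OCC(C)(C)CO
Why: Acid-catalysed acetalisation with azeotropic removal of water masks the aldehyde against the aryllithium of step 8 and makes the phenol more nucleophilic for step 6, the neopentyl glycol acetal being the robust form for a salicylaldehyde.

Step 6
Reactants: 4 3-[(2S)-3,3-dimethyloxiran-2-yl]-N-methoxy-N-methylpropanamide; 7 2-(5,5-dimethyl-1,3-dioxan-2-yl)-5-[(triisopropylsilyl)oxy]phenol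
Product: 8 (4R)-4-{2-(5,5-dimethyl-1,3-dioxan-2-yl)-5-[(triisopropylsilyl)oxy]phenoxy}-5-hydroxy-N-methoxy-N,5-dimethylhexanamide
Conditions: 7 (1.3 equiv), K2CO3 (0.5 equiv), 18-crown-6 (cat.), anhydrous DMF, 90 °C
Reagents that add atoms: none
Why: Base-mediated phenoxide opening of a trisubstituted epoxide is an SN2 reaction at the less substituted carbon, so the aryloxy group should enter at C10 with inversion (S epoxide to R ether) and leave the tertiary alcohol, while the amide, the acetal and the hindered silyl ether tolerate anhydrous carbonate.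

Step 7
Reactants: 9 5-methoxyresorcinol
Product: 10 1-methoxy-3,5-bis(methoxymethoxy)benzene
Conditions: MOMCl (2.5 equiv), iPr2NEt, CH2Cl2, 0 °C to rt
Reagents that add atoms: chloromethyl methyl ether, COCCl
Why: Standard O-alkylation of both phenols gives the bis-MOM ether, whose two acetal oxygens will direct lithiation to the carbon between them.

Step 8
Reactants: 10 1-methoxy-3,5-bis(methoxymethoxy)benzene; 8 (4R)-4-{2-(5,5-dimethyl-1,3-dioxan-2-yl)-5-[(triisopropylsilyl)oxy]phenoxy}-5-hydroxy-N-methoxy-N,5-dimethylhexanamide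
Product: 12 (4R)-4-{2-(5,5-dimethyl-1,3-dioxan-2-yl)-5-[(triisopropylsilyl)oxy]phenoxy}-5-hydroxy-1-[4-methoxy-2,6-bis(methoxymethoxy)phenyl]-5-methylhexan-1-one, via aryllithium 11 (not isolated)
Conditions: 10 (2.5 equiv), n-BuLi (2.4 equiv), THF, 0 °C; then 8, −78 to 0 °C; H2O
Reagents that add atoms: none
Why: Directed ortho-lithiation between the two MOM ethers is followed by a Weinreb ketone synthesis, in which one equivalent of the aryllithium is spent on the tertiary hydroxyl and the chelated tetrahedral intermediate stops the addition at the ketone, with acetal, silyl ether and C10 untouched.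

Step 9
Reactants: 12 (4R)-4-{2-(5,5-dimethyl-1,3-dioxan-2-yl)-5-[(triisopropylsilyl)oxy]phenoxy}-5-hydroxy-1-[4-methoxy-2,6-bis(methoxymethoxy)phenyl]-5-methylhexan-1-one
Product: 13 2-{[(3R)-6-(2,6-dihydroxy-4-methoxyphenyl)-2-hydroxy-2-methyl-6-oxohexan-3-yl]oxy}-4-[(triisopropylsilyl)oxy]benzaldehyde
Conditions: 1 M HCl (aq), MeOH–THF, 40 °C
Reagents that add atoms: water, O
Why: Acid solvolysis removes the two MOM ethers (helped by the neighbouring carbonyl) and the electron-rich aryl acetal in one operation, while the aryl triisopropylsilyl ether and the tertiary alcohol, whose ionisation is disfavoured by the adjacent aryloxy carbon, should withstand dilute aqueous acid in which any cyclic hemiketal reverts to the hydroxy ketone.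

Step 10
Reactants: 13 2-{[(3R)-6-(2,6-dihydroxy-4-methoxyphenyl)-2-hydroxy-2-methyl-6-oxohexan-3-yl]oxy}-4-[(triisopropylsilyl)oxy]benzaldehyde
Product: 15 (10R)-5-hydroxy-10-(2-hydroxypropan-2-yl)-7-methoxy-4'-[(triisopropylsilyl)oxy]flavanone bridged C3–C9H2–C10H–O–C2' (oxepine-fused; mixture at C2 and C3), via cyclic enone 14 (not isolated)
Conditions: pyrrolidine (2 equiv), AcOH (1 equiv), MeCN, 4 Å MS, 60 °C, 0.01 M
Reagents that add atoms: none
Why: Pyrrolidine turns the ring-B aldehyde into an iminium ion, the enamine or enol of the ring-A ketone attacks it through C3, and loss of the amine gives the cyclic enone 14, to whose C2 a ring-A phenol then adds. The closest known chemistry is the amine-mediated Kabbe chromanone synthesis and the Claisen–Schmidt condensation with chalcone-to-flavanone cyclisation, with the first stage made intramolecular as in the known aldol closures of 2-formylphenoxy-tethered carbonyl compounds to 2,3-dihydro-1-benzoxepines. The oxepine closes by a 7-(enolexo)-exo-trig aldol condensation (C2–C3) and the pyranone by a 6-endo-trig oxa-Michael addition (O1–C2). C2 and C3 are new stereocentres that are left uncontrolled as an equilibrating mixture because step 11 removes both, whereas C10 is γ to the ketone, cannot enolise and has no β-leaving-group relationship, so it should keep its R configuration. The step needs one condensation direction and ring closure in preference to oligomerisation: C3 is the only enolisable carbon, the aldehyde is the only electrophile, the two ortho hydroxyls of ring A are equivalent so either gives the same chromanone, high dilution and the substituted tether favour cyclisation, and reversible hemiketal formation or addition by the tertiary alcohol should drain into the hydrogen-bonded 5-hydroxychromanone.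

Step 11
Reactants: 15 (10R)-5-hydroxy-10-(2-hydroxypropan-2-yl)-7-methoxy-4'-[(triisopropylsilyl)oxy]flavanone bridged C3–C9H2–C10H–O–C2'
Product: 16 (10R)-5-hydroxy-10-(2-hydroxypropan-2-yl)-7-methoxy-4'-[(triisopropylsilyl)oxy]flavone bridged C3–C9H2–C10H–O–C2' (oxepine-fused flavone)
Conditions: DDQ (1.5 equiv), 1,4-dioxane, 90 °C
Reagents that add atoms: none
Why: DDQ dehydrogenation of a flavanone takes hydride from C2, which is benzylic to the 2,4-dioxygenated ring B and α to O1, and C3 then loses a proton, so no particular C2/C3 relative configuration is required, the reaction stops at the stable γ-pyrone and C10 lies outside the reacting system.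

Step 12
Reactants: 16 (10R)-5-hydroxy-10-(2-hydroxypropan-2-yl)-7-methoxy-4'-[(triisopropylsilyl)oxy]flavone bridged C3–C9H2–C10H–O–C2'
Product: 17 the 6-iodo derivative of 16
Conditions: BnMe3N+ ICl2− (1.1 equiv), CaCO3, CH2Cl2–MeOH, rt
Reagents that add atoms: benzyltrimethylammonium dichloroiodate, C[N+](C)(C)Cc1ccccc1.Cl[I-]Cl
Why: In this electrophilic aromatic iodination the free 5-hydroxyl of 5-hydroxy-7-alkoxyflavones is known to direct the dichloroiodate to C6, the phloroglucinol-type ring A is far more nucleophilic than ring B (whose oxygens are conjugated to the pyrone and shielded by the bulky silyl group), and C3 is blocked.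

Step 13
Reactants: 18 3-methylbut-1-yne
Product: 19 4,4,5,5-tetramethyl-2-[(E)-3-methylbut-1-en-1-yl]-1,3,2-dioxaborolane
Conditions: pinacolborane (1.05 equiv), Cp2Zr(H)Cl (5 mol%), Et3N (10 mol%), neat, sealed tube, 60 °C
Reagents that add atoms: pinacolborane, CC1(C)OBOC1(C)C
Why: Zirconium-catalysed hydroboration of a terminal alkyne is a syn, anti-Markovnikov addition that places boron on the terminal carbon and so gives the E alkenylboronate.

Step 14
Reactants: 17 the 6-iodo derivative of 16; 19 4,4,5,5-tetramethyl-2-[(E)-3-methylbut-1-en-1-yl]-1,3,2-dioxaborolane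
Product: 20 (10R)-5-hydroxy-10-(2-hydroxypropan-2-yl)-7-methoxy-6-[(E)-3-methylbut-1-en-1-yl]-4'-[(triisopropylsilyl)oxy]flavone bridged C3–C9H2–C10H–O–C2'
Conditions: 19 (1.5 equiv), Pd(OAc)2 (5 mol%), SPhos (10 mol%), K3PO4, THF–H2O, 60 °C
Reagents that add atoms: none
Why: Suzuki–Miyaura coupling proceeds with retention of alkene geometry, and a dialkylbiarylphosphine catalyst copes with the doubly ortho-substituted aryl iodide next to a free phenol, so the E side chain should be installed at C6.

Step 15
Reactants: 20 (10R)-5-hydroxy-10-(2-hydroxypropan-2-yl)-7-methoxy-6-[(E)-3-methylbut-1-en-1-yl]-4'-[(triisopropylsilyl)oxy]flavone bridged C3–C9H2–C10H–O–C2'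
Product: 21 (10R)-5,4'-dihydroxy-10-(2-hydroxypropan-2-yl)-7-methoxy-6-[(E)-3-methylbut-1-en-1-yl]flavone bridged C3–C9H2–C10H–O–C2' (CNP0216454.1)
Conditions: TBAF (1.2 equiv), AcOH (1.2 equiv), THF, 0 °C
Reagents that add atoms: none
Why: Buffered fluoride cleavage of the aryl silyl ether frees the 4'-hydroxyl without acid, so the electron-rich styrenyl alkene, the tertiary alcohol and C10 are not put at risk.

Compound list
1 | 2-methylbut-3-en-2-ol | C=CC(C)(C)O | starting material
2 | ethyl 5-methylhex-4-enoate | CCOC(=O)CCC=C(C)C | intermediate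
3 | N-methoxy-N,5-dimethylhex-4-enamide | CON(C)C(=O)CCC=C(C)C | intermediate
4 | 3-[(2S)-3,3-dimethyloxiran-2-yl]-N-methoxy-N-methylpropanamide | CON(C)C(=O)CC[C@@H]1OC1(C)C | intermediate
5 | 2,4-dihydroxybenzaldehyde | O=Cc1ccc(O)cc1O | starting material
6 | 2-hydroxy-4-[(triisopropylsilyl)oxy]benzaldehyde | O=Cc1ccc(O[Si](C(C)C)(C(C)C)C(C)C)cc1O | intermediate
7 | 2-(5,5-dimethyl-1,3-dioxan-2-yl)-5-[(triisopropylsilyl)oxy]phenol | Oc1cc(O[Si](C(C)C)(C(C)C)C(C)C)ccc1C1OCC(C)(C)CO1 | intermediate
8 | (4R)-4-{2-(5,5-dimethyl-1,3-dioxan-2-yl)-5-[(triisopropylsilyl)oxy]phenoxy}-5-hydroxy-N-methoxy-N,5-dimethylhexanamide | CON(C)C(=O)CC[C@H](C(C)(C)O)Oc1cc(O[Si](C(C)C)(C(C)C)C(C)C)ccc1C1OCC(C)(C)CO1 | intermediate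
9 | 5-methoxyresorcinol | COc1cc(O)cc(O)c1 | starting material
10 | 1-methoxy-3,5-bis(methoxymethoxy)benzene | COCOc1cc(OC)cc(OCOC)c1 | intermediate
11 | [4-methoxy-2,6-bis(methoxymethoxy)phenyl]lithium | COCOc1cc(OC)cc(OCOC)c1[Li] | intermediate (not isolated)
12 | (4R)-4-{2-(5,5-dimethyl-1,3-dioxan-2-yl)-5-[(triisopropylsilyl)oxy]phenoxy}-5-hydroxy-1-[4-methoxy-2,6-bis(methoxymethoxy)phenyl]-5-methylhexan-1-one | COCOc1cc(OC)cc(OCOC)c1C(=O)CC[C@H](C(C)(C)O)Oc1cc(O[Si](C(C)C)(C(C)C)C(C)C)ccc1C1OCC(C)(C)CO1 | intermediate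
13 | 2-{[(3R)-6-(2,6-dihydroxy-4-methoxyphenyl)-2-hydroxy-2-methyl-6-oxohexan-3-yl]oxy}-4-[(triisopropylsilyl)oxy]benzaldehyde | COc1cc(O)c(C(=O)CC[C@H](C(C)(C)O)Oc2cc(O[Si](C(C)C)(C(C)C)C(C)C)ccc2C=O)c(O)c1 | intermediate
14 | (2,6-dihydroxy-4-methoxyphenyl){(2R)-2-(2-hydroxypropan-2-yl)-8-[(triisopropylsilyl)oxy]-2,3-dihydro-1-benzoxepin-4-yl}methanone | COc1cc(O)c(C(=O)C2=Cc3ccc(O[Si](C(C)C)(C(C)C)C(C)C)cc3O[C@@H](C(C)(C)O)C2)c(O)c1 | intermediate (not isolated)
15 | (10R)-5-hydroxy-10-(2-hydroxypropan-2-yl)-7-methoxy-4'-[(triisopropylsilyl)oxy]flavanone bridged C3–C9H2–C10H–O–C2' (mixture at C2 and C3) | COc1cc2c(c(O)c1)C(=O)C1C[C@H](C(C)(C)O)Oc3cc(O[Si](C(C)C)(C(C)C)C(C)C)ccc3C1O2 | intermediate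
16 | (10R)-5-hydroxy-10-(2-hydroxypropan-2-yl)-7-methoxy-4'-[(triisopropylsilyl)oxy]flavone bridged C3–C9H2–C10H–O–C2' | COc1cc2oc3c(c(=O)c2c(O)c1)C[C@H](C(C)(C)O)Oc1cc(O[Si](C(C)C)(C(C)C)C(C)C)ccc1-3 | intermediate
17 | 6-iodo derivative of 16 | COc1cc2oc3c(c(=O)c2c(O)c1I)C[C@H](C(C)(C)O)Oc1cc(O[Si](C(C)C)(C(C)C)C(C)C)ccc1-3 | intermediate
18 | 3-methylbut-1-yne | CC(C)C#C | starting material
19 | 4,4,5,5-tetramethyl-2-[(E)-3-methylbut-1-en-1-yl]-1,3,2-dioxaborolane | CC(C)/C=C/B1OC(C)(C)C(C)(C)O1 | intermediate
20 | 6-[(E)-3-methylbut-1-en-1-yl] derivative of 16 | COc1cc2oc3c(c(=O)c2c(O)c1/C=C/C(C)C)C[C@H](C(C)(C)O)Oc1cc(O[Si](C(C)C)(C(C)C)C(C)C)ccc1-3 | intermediate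
21 | (10R)-5,4'-dihydroxy-10-(2-hydroxypropan-2-yl)-7-methoxy-6-[(E)-3-methylbut-1-en-1-yl]flavone bridged C3–C9H2–C10H–O–C2' (CNP0216454.1) | COc1cc2oc3c(c(=O)c2c(O)c1/C=C/C(C)C)C[C@H](C(C)(C)O)Oc1cc(O)ccc1-3 | target

Total steps: 15. Longest linear sequence: 11 steps (steps 1, 2, 3, 6, 8, 9, 10, 11, 12, 14, 15).

Steps most likely to fail

1. Step 10. The seven-membered aldol closure may lose to intermolecular condensation, the iminium may rest unproductively, or the amine may strip the silyl ether and so deactivate the aldehyde. The fallback sets out from 12 and forms the C2–C3 bond by a Lewis-acid Mukaiyama aldol addition to the acetal instead of an amine-mediated condensation. TMSOTf and Et3N (CH2Cl2, 0 °C) should convert 12 into the silyl enol ether that also carries a trimethylsilyl ether on the tertiary alcohol F1. After removal of the amine salts, catalytic TMSOTf at −78 °C should ionise the aryl dioxane to an oxocarbenium ion, which the enol ether attacks to close the oxepine and give the β-alkoxy ketone F2. Treatment with 1 M HCl in MeOH–THF at 40–50 °C should then remove the trimethylsilyl and MOM groups and expel the alkoxy group from C2 to give enone 14, to which the freed phenol adds. The fallback comes back to the route at 15.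

2. Step 6. Substitution at the hindered C10 may be so slow that the temperature it needs causes migration or loss of the silyl group. The fallback sets out from 5 and carries the 4-oxygen through the hot step as a base-stable allyl ether. Allyl bromide and K2CO3 in acetone should alkylate the 4-hydroxyl of 5 to give 4-(allyloxy)-2-hydroxybenzaldehyde F3, and acetalisation as in step 5 gives 5-(allyloxy)-2-(5,5-dimethyl-1,3-dioxan-2-yl)phenol F4. F4 can open epoxide 4 under forcing conditions (Cs2CO3, DMF, 120 °C) to the allyl ether amide F5. Pd(PPh3)4 with morpholine in THF removes the allyl group to give the phenol amide F6, and TIPSCl with imidazole silylates only the phenol. The fallback comes back to the route at 8.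

3. Step 12. Iodination may show poor site selectivity between C6, C8 and ring B. The fallback sets out from 16 and uses a reaction that can only occur ortho to the single free phenol. Formylation through the magnesium phenoxide (MgCl2, Et3N, paraformaldehyde, MeCN, reflux) delivers formaldehyde within the metal phenoxide complex and should give the 6-carbaldehyde F7. Julia–Kocienski olefination of F7 with 5-[(2-methylpropyl)sulfonyl]-1-phenyl-1H-tetrazole and excess KN(SiMe3)2 (DME, −60 °C to rt) should give the E alkene. The fallback comes back to the route at 20 and bypasses 17 and step 14.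

Further compounds
F1 | step 10 | (Z)-trimethylsilyl enol ether of 12 with the tertiary alcohol as trimethylsilyl ether | COCOc1cc(OC)cc(OCOC)c1/C(O[Si](C)(C)C)=C/C[C@H](C(C)(C)O[Si](C)(C)C)Oc1cc(O[Si](C(C)C)(C(C)C)C(C)C)ccc1C1OCC(C)(C)CO1
F2 | step 10 | (2R)-4-[4-methoxy-2,6-bis(methoxymethoxy)benzoyl]-5-[2,2-dimethyl-3-(trimethylsilyloxy)propoxy]-2-[2-(trimethylsilyloxy)propan-2-yl]-8-[(triisopropylsilyl)oxy]-2,3,4,5-tetrahydro-1-benzoxepine (mixture at C4 and C5) | COCOc1cc(OC)cc(OCOC)c1C(=O)C1C[C@H](C(C)(C)O[Si](C)(C)C)Oc2cc(O[Si](C(C)C)(C(C)C)C(C)C)ccc2C1OCC(C)(C)CO[Si](C)(C)C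
F3 | step 6 | 4-(allyloxy)-2-hydroxybenzaldehyde | C=CCOc1ccc(C=O)c(O)c1
F4 | step 6 | 5-(allyloxy)-2-(5,5-dimethyl-1,3-dioxan-2-yl)phenol | C=CCOc1ccc(C2OCC(C)(C)CO2)c(O)c1
F5 | step 6 | (4R)-4-[5-(allyloxy)-2-(5,5-dimethyl-1,3-dioxan-2-yl)phenoxy]-5-hydroxy-N-methoxy-N,5-dimethylhexanamide | CON(C)C(=O)CC[C@H](C(C)(C)O)Oc1cc(OCC=C)ccc1C1OCC(C)(C)CO1
F6 | step 6 | (4R)-4-[2-(5,5-dimethyl-1,3-dioxan-2-yl)-5-hydroxyphenoxy]-5-hydroxy-N-methoxy-N,5-dimethylhexanamide | CON(C)C(=O)CC[C@H](C(C)(C)O)Oc1cc(O)ccc1C1OCC(C)(C)CO1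
F7 | step 12 | 6-formyl derivative of 16 | COc1cc2oc3c(c(=O)c2c(O)c1C=O)C[C@H](C(C)(C)O)Oc1cc(O[Si](C(C)C)(C(C)C)C(C)C)ccc1-3
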